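The readings are calculated for substances that don't exist; the scatter is artificial.

A small charge of electrophile, 0.010 M, reacts with nucleophile dissolving from a held gas to give target and acid set free, and free base is there to take up the acid. The flasks delta, eta and zeta differ in free base, and the question is what fraction of the charge has reacted by 15 min.

in all of them: electrophile 0.010 M; gas 0.58 mM (held)
- alder: free base 0.030 M; run made earlier
- oak: free base 0.052 M; run made earlier
- delta: free base 0.0200 M; time 15 min
- eta: free base 0.0260 M; time 15 min
- zeta: free base 0.0340 M; time 15 min

| run | time / min | electrophile / % | target / % |
|---|---|---|---|
| alder | 1.00 | 92.7 | 7.9 |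
| alder | 3.00 | 76.3 | 23.3 |
| alder | 5.00 | 63.5 | 38.0 |
| alder | 8.00 | 45.7 | 54.4 |
| alder | 12.0 | 28.2 | 70.9 |
| alder | 15.0 | 19.6 | 80.1 |
| oak | 1.33 | 89.3 | 10.3 |
| oak | 2.00 | 83.2 | 17.5 |
| oak | 3.00 | 76.0 | 24.3 |
| oak | 5.00 | 61.5 | 38.0 |
| oak | 10.0 | 35.5 | 64.9 |
| oak | 15.0 | 19.3 | 80.7 |

(standard deviation of a reading: 0.5 percentage points)

- amounts and yields of target count crystals too
- given per volume of solution although it is solid: crystals
- at the start none of nucleophile is dissolved
- the numbers in the tables scatter with a standard deviation of 0.5 percentage points
- steps thought possible: electrophile + nucleophile -> acid set free + target; nucleophile + acid set free <-> protonated nucleophile; electrophile -> decomposition product; gas <-> nucleophile; acid set free + free base <-> salt of the base; crystals <-> target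

- part of the electrophile that has reacted at the end, delta
- part of the electrophile that has reacted at the end, eta
- part of the electrophile that has reacted at the end, zeta
- what raising the concentration of free base from its lowest to its highest value here does to the part of the electrophile that has reacted (changes below 5 percentage points count as none) (it rises / it falls / no change)

*What do you freeze?* The pace of the electrophile, meaning ln(1 / fraction of the charge left) divided by the time of reading, a pseudo-first-order constant. Alder and oak together give 0.109 /min at 15 min.

*Why may it cross from one amount of free base to another?* Oak has 1.73 times the free base of alder, yet their fractions left differ by 0.3 percentage points, with a scatter of 0.5 points.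

*But delta has less free base than either run. Can it run short?* If the whole charge of electrophile reacted and every bit of acid went to the free base, delta would lose 50.0% of its charge of free base, which leaves 50.0% of it.

*Is the pace really constant?* No. At 3.00 min the same two runs give 0.0908 /min, which is less than the pace at 15 min. So the pace I carry is the one read at 15.0 min, and delta, eta and zeta are asked at that same time.

*Your figure?* 80.6% reacted in each flask, hence no change.

The forecast gives 80%, 80.2% and 80.3% with no change, in its words “I expect about 80% in each”, a shade under my figure.

The flasks give 79.4% for delta, 79.8% for eta and 80.3% for zeta, a rise of 0.93 points from delta to zeta, under the 5 points that counts as a change, which is no change.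

    electrophile + nucleophile → acid set free + target (k = 250 /M/min)
    nucleophile + acid set free ⇌ protonated nucleophile, settled at all times (K = 7.90 × 10⁵ /M)
    electrophile → decomposition product (k = 5.90 × 10⁻⁵ /min)
    gas ⇌ nucleophile, rate k4*(csat - [nucleophile]) (kL = 5.20 /min)
    acid set free + free base ⇌ salt of the base, settled at all times (K = 24000 /M)
    crystals ⇌ target, rate k6*(cs6 - [target]) while solid is left; crystals form when [target] > cs6 (solubility = 4.50 mM, k = 1.40 /min)

Delta's own pace at 15 min comes to 0.105 /min, beside the 0.109 /min carried from alder and oak. The neighbouring flask is delta read at 4.0 min, an early stage, so I use the early pace of 0.0908 /min, and it gives 30.5% reacted. In that neighbouring flask more of the charge is still electrophile than has reacted, with 70% left and 30.1% reacted.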